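Start from how slow theta gets near 30% conversion: I reckon both orders asked for this flask from that slowness.

| flask | substrate | reagent | free catalyst | remark |
|---|---|---|---|---|
| epsilon | 24 mM | 1 equiv | 2.3 mol% | run made earlier |
| beta | 37 mM | 1 equiv | 2.3 mol% | run made earlier |
| theta | 49 mM | 1 equiv | 3.4 mol% | run made earlier |
| flask | 49 mM | 1.00 equiv | 2.3 mol% |  |

| run | time / min | product / % | substrate / % |
|---|---|---|---|
| epsilon | 3.00 | 1.6 | 97.9 |
| epsilon | 5.00 | 3.3 | 95.4 |
| epsilon | 8.00 | 6.2 | 94.2 |
| epsilon | 12.0 | 8.4 | 92.5 |
| epsilon | 20.0 | 12.4 | 87.9 |
| epsilon | 40.0 | 18.2 | 80.5 |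
| beta | 3.00 | 3.7 | 97.1 |
| beta | 5.00 | 5.0 | 93.3 |
| beta | 8.00 | 9.1 | 90.9 |
| beta | 12.0 | 13.3 | 87.4 |
| beta | 20.0 | 18.7 | 80.9 |
| beta | 40.0 | 27.0 | 73.0 |
| theta | 3.00 | 6.6 | 93.5 |
| theta | 5.00 | 10.3 | 88.3 |
| theta | 10.0 | 18.5 | 79.9 |
| theta | 20.0 | 28.6 | 69.2 |
| theta | 40.0 | 38.9 | 58.9 |

(standard deviation of a reading: 0.5 percentage points)

* apparent order in reagent when 30% of the substrate are converted (percent change of the rate of making product for one percent more reagent charged)
* apparent order in free catalyst when 30% of the substrate are converted (percent change of the rate of making product for one percent more free catalyst charged)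

- the numbers in the tables scatter with a standard deviation of 0.5 percentage points
- on the list of suspects stand: reagent + free catalyst <-> catalyst intermediate A; catalyst intermediate B <-> free catalyst + product; substrate + catalyst intermediate A <-> catalyst intermediate B; reagent <-> dormant form

Over the first 5.00 min, epsilon and theta give starting rates per catalyst and per reagent that differ by a ratio of only 1.03. Substrate and reagent were charged equally in these runs, so they can't be separated; I assign that order to reagent and take the rate as proportional to catalyst times reagent left.

Theta's starting rate over its mean rate from 10.0 min to 40.0 min, a window spanning 30% product, is 3.03: call this the fall factor. Plain consumption gives 1.43, so the fall is larger, and the reagent seems to be leaking elsewhere, into the dormant form.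

Suppose the leak and product draw on reagent in a fixed proportion. At fixed conversion, extra reagent then adds to what is left, so the reagent order equals the fall factor. One percent more catalyst trims the dormant amount by one percent, so the catalyst order is the fall factor times the unconverted fraction. Using theta as a stand-in, I reckon 3.03 and 2.12.

The forecast differs, at 0.8 (0.4 to 1.3) and 0.95 (0.75 to 1.05), holding that “Reagent therefore looks nearly saturating early”.

The flask gives 2.4 and 1.6.

    reagent + free catalyst ⇌ catalyst intermediate A (K = 22.0 L mol⁻¹, k = 28.0 L mol⁻¹ min⁻¹)
    catalyst intermediate B ⇌ free catalyst + product (K = 0.0300 M, k = 8.20 min⁻¹)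
    substrate + catalyst intermediate A ⇌ catalyst intermediate B (K = 230 L mol⁻¹, k = 120 L mol⁻¹ min⁻¹)
    reagent ⇌ dormant form (K = 1.50, k = 0.0240 min⁻¹)

In the flask at 0.500 h, substrate stood at 71.2%, and charge over reagent left was 2.65, below theta's fall factor of 3.03. Until then, reagent fed catalyst intermediate A while also passing into the dormant form, which reached 16.3 mM as product reached 28.1%. By 1.00 h, reagent in the flask was down to 24% of its charge, less than the 62% of substrate left, and the dormant form held 18.2 mM.

Readings and results are simulated from invented constants.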